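**Retrosynthetic overview**

- The target is reached from a flavone in which ring C is already closed, by three finishing steps: hydrolysis of a 6,7-ketal, methylation of the 7-hydroxyl, and removal of a benzyl group from O2'.
- Ring C is disconnected at O1–C8a, C4–C4a and O1–C2: a tetra-oxygenated ring A aryne (from an o-silylaryl triflate) inserts into the C–O bond of 3-[2-(benzyloxy)-6-methoxyphenyl]propiolic acid, and the resulting o-acylphenoxide closes the pyranone. Rings A and B are bought as benzene rings; ring C is the only ring formed.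
- The strategy rests on this feature: C8a (bearing O1) and C4a (bearing C4) are adjacent ring A carbons flanked by C8–OMe and C5–OMe, and the C6 and C7 oxygens are tied in one ketal. The aryne across C8a/C4a therefore has a mirror plane and takes up O1 and C4 without a regiochemical choice. O6 and O7 are told apart only later, by the acidity that the C4 carbonyl gives to the 7-hydroxyl.
- The silyl triflate comes from 2,3-dihydroxy-4-methoxybenzaldehyde (ketal, Baeyer–Villiger, methylation, ortho-lithiation/oxidation, bromination, retro-Brook/triflation). The acid comes from 2-hydroxy-6-methoxybenzaldehyde (benzylation, Corey–Fuchs olefination, carboxylation).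

Key step: step 10

Remark: the C6/C7 oxygens are tied as a diphenylmethylene ketal, not an isopropylidene ketal. It is put on irreversibly with a gem-dichloride even though the catechol carries an ortho formyl group (which slows acid-catalysed acetone exchange), and it is removed by aqueous acetic acid, which leaves a benzyl ether alone; the symmetry argument is unchanged.

Remark: the fourth ring A oxygen is taken from the formyl group of the starting aldehyde by Baeyer–Villiger oxidation. A second ortho-lithiation of a 4-methoxy-1,3-benzodioxole cannot be relied on to go to C7, because the methoxy group competes as director for C5 and would lead to the unsymmetric 4,5-dimethoxy isomer.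

Assumption: 2,3-dihydroxy-4-methoxybenzaldehyde, dichlorodiphenylmethane and 2-hydroxy-6-methoxybenzaldehyde are taken as commercial.

**Route**

Step 1
Reactants: 1 2,3-dihydroxy-4-methoxybenzaldehyde; 2 dichlorodiphenylmethane
Product: 3 7-methoxy-2,2-diphenyl-1,3-benzodioxole-4-carbaldehyde
Conditions: Ph2CCl2 (1.2 equiv), Ph2O, 175 °C, N2 sweep
Reagents that add atoms: none
Why: Double O-alkylation of the catechol by the benzhydrylic gem-dichloride (diphenylmethylene ketal formation through the diaryl-stabilised cation) is irreversible and tolerates the ortho formyl group.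

Step 2
Reactants: 3 7-methoxy-2,2-diphenyl-1,3-benzodioxole-4-carbaldehyde
Product: 5 7-methoxy-2,2-diphenyl-1,3-benzodioxol-4-ol, via aryl formate 4 (not isolated)
Conditions: mCPBA, CH2Cl2, 0 °C to rt; then K2CO3 (cat.), MeOH, rt, N2
Reagents that add atoms: mCPBA (3-chloroperoxybenzoic acid), O=C(OO)c1cccc(Cl)c1
Why: Baeyer–Villiger oxidation in which the electron-rich aryl group (ortho and para to oxygen) migrates in preference to hydride, followed by mild methanolysis of the formate that leaves the ketal untouched.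

Step 3
Reactants: 5 7-methoxy-2,2-diphenyl-1,3-benzodioxol-4-ol
Product: 6 4,7-dimethoxy-2,2-diphenyl-1,3-benzodioxole
Conditions: MeI, K2CO3, acetone, reflux
Reagents that add atoms: iodomethane, CI
Why: Williamson O-methylation of the phenoxide gives the symmetric tetra-oxygenated arene in which C5 and C6 are equivalent.

Step 4
Reactants: 6 4,7-dimethoxy-2,2-diphenyl-1,3-benzodioxole
Product: 9 4,7-dimethoxy-2,2-diphenyl-1,3-benzodioxol-5-ol, via aryllithium 7 (not isolated), via dimethyl arylboronate 8 (not isolated)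
Conditions: n-BuLi, TMEDA, THF, 0 °C; B(OMe)3, −78 °C to rt; AcOH, 30% H2O2, 0 °C to rt
Reagents that add atoms: hydrogen peroxide, OO
Why: Directed ortho-metalation next to a methoxy group (the only ring hydrogens left are the two equivalent ones), borylation and ipso-oxidation of the arylboronate place the fifth oxygen without a regiochemical choice.

Step 5
Reactants: 9 4,7-dimethoxy-2,2-diphenyl-1,3-benzodioxol-5-ol
Product: 10 6-bromo-4,7-dimethoxy-2,2-diphenyl-1,3-benzodioxol-5-ol
Conditions: NBS (1.0 equiv), CH2Cl2, −78 to −20 °C, dark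
Reagents that add atoms: N-bromosuccinimide, O=C1CCC(=O)N1Br
Why: Electrophilic aromatic bromination at the single free ring position, which is ortho to the hydroxyl group; low temperature and anhydrous conditions are chosen to hold back oxidation of the electron-rich phenol.

Step 6
Reactants: 10 6-bromo-4,7-dimethoxy-2,2-diphenyl-1,3-benzodioxol-5-ol
Product: 13 4,7-dimethoxy-2,2-diphenyl-6-(trimethylsilyl)-1,3-benzodioxol-5-yl trifluoromethanesulfonate, via trimethylsilyl ether 11 (not isolated), via lithium silylphenoxide 12 (not isolated)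
Conditions: HMDS, THF, 65 °C, then evaporation; n-BuLi, THF, −78 °C; Tf2O, −78 °C to rt
Reagents that add atoms: hexamethyldisilazane, C[Si](C)(C)N[Si](C)(C)C; trifluoromethanesulfonic anhydride, O=S(=O)(OS(=O)(=O)C(F)(F)F)C(F)(F)F
Why: O-silylation, bromine–lithium exchange and 1,3 O-to-C silyl shift (retro-Brook rearrangement) give the o-silylphenoxide, which is trapped as the triflate, the standard way to an o-silylaryl triflate.

Step 7
Reactants: 14 2-hydroxy-6-methoxybenzaldehyde
Product: 15 2-(benzyloxy)-6-methoxybenzaldehyde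
Conditions: BnBr, K2CO3, DMF, rt
Reagents that add atoms: benzyl bromide, BrCc1ccccc1
Why: Williamson benzylation of the phenol, which protects O2' with a group stable to organolithium, fluoride and aqueous acid.

Step 8
Reactants: 15 2-(benzyloxy)-6-methoxybenzaldehyde
Product: 16 1-(benzyloxy)-2-(2,2-dibromoethenyl)-3-methoxybenzene
Conditions: CBr4, PPh3, Zn, CH2Cl2, 0 °C to rt
Reagents that add atoms: carbon tetrabromide, BrC(Br)(Br)Br
Why: First stage of the Corey–Fuchs sequence, a Wittig-type dibromo-olefination of the aldehyde by the ylide Ph3P=CBr2.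

Step 9
Reactants: 16 1-(benzyloxy)-2-(2,2-dibromoethenyl)-3-methoxybenzene
Product: 18 3-[2-(benzyloxy)-6-methoxyphenyl]prop-2-ynoic acid, via lithium acetylide 17 (not isolated)
Conditions: n-BuLi (2.2 equiv), THF, −78 °C; CO2 (g), −78 °C to rt; aq. HCl
Reagents that add atoms: carbon dioxide, O=C=O
Why: Second stage of the Corey–Fuchs sequence, in which bromine–lithium exchange and loss of bromide (Fritsch–Buttenberg–Wiechell type) give the lithium acetylide, which is carboxylated by CO2.

Step 10
Reactants: 13 4,7-dimethoxy-2,2-diphenyl-6-(trimethylsilyl)-1,3-benzodioxol-5-yl trifluoromethanesulfonate (1.5 equiv); 18 3-[2-(benzyloxy)-6-methoxyphenyl]prop-2-ynoic acid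
Product: 21 6-[2-(benzyloxy)-6-methoxyphenyl]-4,9-dimethoxy-2,2-diphenyl-8H-[1,3]dioxolo[4,5-g]chromen-8-one (the 6,7-diphenylmethylene ketal of 2-[2-(benzyloxy)-6-methoxyphenyl]-6,7-dihydroxy-5,8-dimethoxy-4H-chromen-4-one), via aryne 19 (not isolated), via cesium acylphenoxide 20 (not isolated)
Conditions: CsF (4 equiv), THF, 125 °C, sealed tube
Reagents that add atoms: none
Why: Fluoride removes the trimethylsilyl group of 13 and triflate leaves, giving aryne 19, whose two reactive carbons (the later C8a and C4a) are related by the mirror plane of the ring, so the cesium carboxylate of 18 can add to either and give the same 2-(acyloxy)aryl anion. That anion attacks its own ester carbonyl through a four-membered alkoxide that opens to the o-acylphenoxide 20, so C8a–O1 and C4a–C4 are made by insertion of the aryne into the acid C–O bond, the known fluoride-induced reaction of arynes with carboxylic acids, which with alkynoic acids runs on to chromones. Ring C is closed by 6-endo-dig oxa-Michael addition of the phenoxide oxygen to the β-carbon of the ynone (O1–C2), followed by protonation at C3. No stereocentre is formed. The step needs insertion to outrun protonation of the aryl anion (which would stop at the aryl ester) and 6-endo to outrun 5-exo closure (which would give an aurone); the aprotic medium at high temperature, the intramolecular acyl transfer and the polarisation of the ynone towards C2 should secure both, and the symmetry of 19 removes the question of which aryne carbon takes the oxygen.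

Step 11
Reactants: 21 6-[2-(benzyloxy)-6-methoxyphenyl]-4,9-dimethoxy-2,2-diphenyl-8H-[1,3]dioxolo[4,5-g]chromen-8-one
Product: 22 2-[2-(benzyloxy)-6-methoxyphenyl]-6,7-dihydroxy-5,8-dimethoxy-4H-chromen-4-one
Conditions: AcOH–H2O (4:1), 100 °C, Ar
Reagents that add atoms: none
Why: Acid hydrolysis of the diaryl ketal through the diphenyl(aryloxy)methyl cation, under conditions to which the benzyl ether and the four methyl ethers are stable.

Step 12
Reactants: 22 2-[2-(benzyloxy)-6-methoxyphenyl]-6,7-dihydroxy-5,8-dimethoxy-4H-chromen-4-one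
Product: 23 2-[2-(benzyloxy)-6-methoxyphenyl]-6-hydroxy-5,7,8-trimethoxy-4H-chromen-4-one
Conditions: MeI (1.05 equiv), KHCO3, DMF, rt
Reagents that add atoms: iodomethane, CI
Why: Chemoselective Williamson methylation, in which the 7-hydroxyl (para to the C4 carbonyl through C4a, a vinylogous acid) is the one ionised by hydrogencarbonate, so its phenoxide is alkylated while the 6-hydroxyl stays protonated.

Step 13
Reactants: 23 2-[2-(benzyloxy)-6-methoxyphenyl]-6-hydroxy-5,7,8-trimethoxy-4H-chromen-4-one
Product: 24 6-hydroxy-2-(2-hydroxy-6-methoxyphenyl)-5,7,8-trimethoxy-4H-chromen-4-one (6,2'-dihydroxy-5,7,8,6'-tetramethoxyflavone)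
Conditions: H2 (1 atm), Pd/C, EtOAc–MeOH, rt
Reagents that add atoms: none
Why: Hydrogenolysis of the benzyl aryl ether over palladium under conditions mild enough to leave the C2–C3 double bond of the pyranone intact.

**Compound list**

1 | 2,3-dihydroxy-4-methoxybenzaldehyde | COc1ccc(C=O)c(O)c1O | starting material
2 | dichlorodiphenylmethane | ClC(Cl)(c1ccccc1)c1ccccc1 | starting material
3 | 7-methoxy-2,2-diphenyl-1,3-benzodioxole-4-carbaldehyde | COc1ccc(C=O)c2OC(c3ccccc3)(c3ccccc3)Oc12 | intermediate
4 | 7-methoxy-2,2-diphenyl-1,3-benzodioxol-4-yl formate | COc1ccc(OC=O)c2OC(c3ccccc3)(c3ccccc3)Oc12 | intermediate (not isolated)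
5 | 7-methoxy-2,2-diphenyl-1,3-benzodioxol-4-ol | COc1ccc(O)c2OC(c3ccccc3)(c3ccccc3)Oc12 | intermediate
6 | 4,7-dimethoxy-2,2-diphenyl-1,3-benzodioxole | COc1ccc(OC)c2OC(c3ccccc3)(c3ccccc3)Oc12 | intermediate
7 | (4,7-dimethoxy-2,2-diphenyl-1,3-benzodioxol-5-yl)lithium | [Li]c1cc(OC)c2OC(c3ccccc3)(c3ccccc3)Oc2c1OC | intermediate (not isolated)
8 | dimethyl (4,7-dimethoxy-2,2-diphenyl-1,3-benzodioxol-5-yl)boronate | COB(OC)c1cc(OC)c2OC(c3ccccc3)(c3ccccc3)Oc2c1OC | intermediate (not isolated)
9 | 4,7-dimethoxy-2,2-diphenyl-1,3-benzodioxol-5-ol | Oc1cc(OC)c2OC(c3ccccc3)(c3ccccc3)Oc2c1OC | intermediate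
10 | 6-bromo-4,7-dimethoxy-2,2-diphenyl-1,3-benzodioxol-5-ol | Oc1c(Br)c(OC)c2OC(c3ccccc3)(c3ccccc3)Oc2c1OC | intermediate
11 | [(6-bromo-4,7-dimethoxy-2,2-diphenyl-1,3-benzodioxol-5-yl)oxy]trimethylsilane | C[Si](C)(C)Oc1c(Br)c(OC)c2OC(c3ccccc3)(c3ccccc3)Oc2c1OC | intermediate (not isolated)
12 | lithium 4,7-dimethoxy-2,2-diphenyl-6-(trimethylsilyl)-1,3-benzodioxol-5-olate | [Li]Oc1c([Si](C)(C)C)c(OC)c2OC(c3ccccc3)(c3ccccc3)Oc2c1OC | intermediate (not isolated)
13 | 4,7-dimethoxy-2,2-diphenyl-6-(trimethylsilyl)-1,3-benzodioxol-5-yl trifluoromethanesulfonate | FC(F)(F)S(=O)(=O)Oc1c([Si](C)(C)C)c(OC)c2OC(c3ccccc3)(c3ccccc3)Oc2c1OC | intermediate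
14 | 2-hydroxy-6-methoxybenzaldehyde | COc1cccc(O)c1C=O | starting material
15 | 2-(benzyloxy)-6-methoxybenzaldehyde | COc1cccc(OCc2ccccc2)c1C=O | intermediate
16 | 1-(benzyloxy)-2-(2,2-dibromoethenyl)-3-methoxybenzene | COc1cccc(OCc2ccccc2)c1C=C(Br)Br | intermediate
17 | {[2-(benzyloxy)-6-methoxyphenyl]ethynyl}lithium | [Li]C#Cc1c(OC)cccc1OCc1ccccc1 | intermediate (not isolated)
18 | 3-[2-(benzyloxy)-6-methoxyphenyl]prop-2-ynoic acid | COc1cccc(OCc2ccccc2)c1C#CC(=O)O | intermediate
19 | 5,6-didehydro-4,7-dimethoxy-2,2-diphenyl-1,3-benzodioxole (aryne) | COC1=C2OC(c3ccccc3)(c3ccccc3)OC2=C(OC)C#C1 | intermediate (not isolated)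
20 | cesium 6-{3-[2-(benzyloxy)-6-methoxyphenyl]prop-2-ynoyl}-4,7-dimethoxy-2,2-diphenyl-1,3-benzodioxol-5-olate | COc1cccc(OCc2ccccc2)c1C#CC(=O)c1c([O-])c(OC)c2OC(c3ccccc3)(c3ccccc3)Oc2c1OC.[Cs+] | intermediate (not isolated)
21 | 6-[2-(benzyloxy)-6-methoxyphenyl]-4,9-dimethoxy-2,2-diphenyl-8H-[1,3]dioxolo[4,5-g]chromen-8-one | COc1cccc(OCc2ccccc2)c1-c1cc(=O)c2c(OC)c3OC(c4ccccc4)(c4ccccc4)Oc3c(OC)c2o1 | intermediate
22 | 2-[2-(benzyloxy)-6-methoxyphenyl]-6,7-dihydroxy-5,8-dimethoxy-4H-chromen-4-one | COc1cccc(OCc2ccccc2)c1-c1cc(=O)c2c(OC)c(O)c(O)c(OC)c2o1 | intermediate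
23 | 2-[2-(benzyloxy)-6-methoxyphenyl]-6-hydroxy-5,7,8-trimethoxy-4H-chromen-4-one | COc1cccc(OCc2ccccc2)c1-c1cc(=O)c2c(OC)c(O)c(OC)c(OC)c2o1 | intermediate
24 | 6-hydroxy-2-(2-hydroxy-6-methoxyphenyl)-5,7,8-trimethoxy-4H-chromen-4-one | COc1cccc(O)c1-c1cc(=O)c2c(OC)c(O)c(OC)c(OC)c2o1 | target

**Step count**

Total steps: 13. Longest linear sequence: 10 steps (steps 1–6, then 10–13); the acid branch (steps 7–9) is 3 steps.

**Steps most likely to fail**

1. Step 10 (aryne insertion and ring C closure).
   - What may go wrong: protonation of the 2-(acyloxy)aryl anion before acyl transfer, so that the reaction stops at the aryl ester; loss of CO2 from the cesium arylpropiolate at 125 °C; 5-exo closure of the phenoxide to an aurone; O-arylation of the phenoxide by a second aryne.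
   - Fallback: ring C is built by palladium-catalysed carbonylative annulation, with C4 coming from CO. It sets out from 9 and 16. Iodination of 9 (NIS, CH2Cl2, −40 °C) should give 6-iodo-4,7-dimethoxy-2,2-diphenyl-1,3-benzodioxol-5-ol F1. Treatment of 16 with n-BuLi (2.2 equiv, THF, −78 °C) gives acetylide 17, which on quenching with aqueous NH4Cl gives 1-(benzyloxy)-2-ethynyl-3-methoxybenzene F2. F1 and F2 under CO (20 bar) with PdCl2(PPh3)2 in Et2NH at 120 °C should give 3-[2-(benzyloxy)-6-methoxyphenyl]-1-(6-hydroxy-4,7-dimethoxy-2,2-diphenyl-1,3-benzodioxol-5-yl)prop-2-yn-1-one F3, which closes under the amine conditions by 6-endo addition. The route is rejoined at 21.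

2. Step 12 (selective methylation of O7).
   - What may go wrong: over-methylation to the 6,7-dimethyl ether, or alkylation at O6 after proton exchange within the catechol monoanion.
   - Fallback: the two hydroxyls are told apart by selective deacylation instead of selective alkylation. It sets out from 22. Ac2O in pyridine should give 2-[2-(benzyloxy)-6-methoxyphenyl]-5,8-dimethoxy-4-oxo-4H-chromene-6,7-diyl diacetate F4. PhSH with imidazole in NMP at 0 °C should remove only the 7-acetyl group, the ester of the more acidic phenol, to give 2-[2-(benzyloxy)-6-methoxyphenyl]-7-hydroxy-5,8-dimethoxy-4-oxo-4H-chromen-6-yl acetate F5. Mitsunobu methylation (MeOH, PPh3, DIAD, THF) should give 2-[2-(benzyloxy)-6-methoxyphenyl]-5,7,8-trimethoxy-4-oxo-4H-chromen-6-yl acetate F6. K2CO3 in MeOH removes the acetate, and the route is rejoined at 23.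

3. Step 5 (bromination of the penta-oxygenated phenol).
   - What may go wrong: oxidation of the electron-rich phenol by NBS to quinoid products, with loss of the ketal, in place of ring bromination.
   - Fallback: the silyl group is introduced by carbamate-directed ortho-metalation, with no halogenation. It sets out from 9. Et2NCOCl with NaH in THF should give 4,7-dimethoxy-2,2-diphenyl-1,3-benzodioxol-5-yl diethylcarbamate F7. s-BuLi with TMEDA in THF at −78 °C should lithiate C6, which lies between the carbamate and a methoxy group, to give 6-lithio-4,7-dimethoxy-2,2-diphenyl-1,3-benzodioxol-5-yl diethylcarbamate F8. TMSCl converts this to 4,7-dimethoxy-2,2-diphenyl-6-(trimethylsilyl)-1,3-benzodioxol-5-yl diethylcarbamate F9. LiAlH4 in THF (0 °C to rt) cleaves the carbamate to 4,7-dimethoxy-2,2-diphenyl-6-(trimethylsilyl)-1,3-benzodioxol-5-ol F10. Deprotonation with n-BuLi at −78 °C gives the lithium phenoxide 12, where the route is rejoined; Tf2O then gives 13 as in step 6, so steps 5 and 6 are bypassed.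

**Further compounds**

F1 | step 10 | 6-iodo-4,7-dimethoxy-2,2-diphenyl-1,3-benzodioxol-5-ol | Oc1c(I)c(OC)c2OC(c3ccccc3)(c3ccccc3)Oc2c1OC
F2 | step 10 | 1-(benzyloxy)-2-ethynyl-3-methoxybenzene | COc1cccc(OCc2ccccc2)c1C#C
F3 | step 10 | 3-[2-(benzyloxy)-6-methoxyphenyl]-1-(6-hydroxy-4,7-dimethoxy-2,2-diphenyl-1,3-benzodioxol-5-yl)prop-2-yn-1-one | COc1cccc(OCc2ccccc2)c1C#CC(=O)c1c(O)c(OC)c2OC(c3ccccc3)(c3ccccc3)Oc2c1OC
F4 | step 12 | 2-[2-(benzyloxy)-6-methoxyphenyl]-5,8-dimethoxy-4-oxo-4H-chromene-6,7-diyl diacetate | COc1cccc(OCc2ccccc2)c1-c1cc(=O)c2c(OC)c(OC(C)=O)c(OC(C)=O)c(OC)c2o1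
F5 | step 12 | 2-[2-(benzyloxy)-6-methoxyphenyl]-7-hydroxy-5,8-dimethoxy-4-oxo-4H-chromen-6-yl acetate | COc1cccc(OCc2ccccc2)c1-c1cc(=O)c2c(OC)c(OC(C)=O)c(O)c(OC)c2o1
F6 | step 12 | 2-[2-(benzyloxy)-6-methoxyphenyl]-5,7,8-trimethoxy-4-oxo-4H-chromen-6-yl acetate | COc1cccc(OCc2ccccc2)c1-c1cc(=O)c2c(OC)c(OC(C)=O)c(OC)c(OC)c2o1
F7 | step 5 | 4,7-dimethoxy-2,2-diphenyl-1,3-benzodioxol-5-yl diethylcarbamate | CCN(CC)C(=O)Oc1cc(OC)c2OC(c3ccccc3)(c3ccccc3)Oc2c1OC
F8 | step 5 | 6-lithio-4,7-dimethoxy-2,2-diphenyl-1,3-benzodioxol-5-yl diethylcarbamate | CCN(CC)C(=O)Oc1c([Li])c(OC)c2OC(c3ccccc3)(c3ccccc3)Oc2c1OC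
F9 | step 5 | 4,7-dimethoxy-2,2-diphenyl-6-(trimethylsilyl)-1,3-benzodioxol-5-yl diethylcarbamate | CCN(CC)C(=O)Oc1c([Si](C)(C)C)c(OC)c2OC(c3ccccc3)(c3ccccc3)Oc2c1OC
F10 | step 5 | 4,7-dimethoxy-2,2-diphenyl-6-(trimethylsilyl)-1,3-benzodioxol-5-ol | Oc1c([Si](C)(C)C)c(OC)c2OC(c3ccccc3)(c3ccccc3)Oc2c1OC
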